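The benzene ring is built, not bought: the arene C1–C6 bond is disconnected. The ring's oxygen pattern (OH on C2 and C4, OMe on C3 between them, C5 and C6 oxygen-free) is that of a folded 1,3-diketone with a methoxylated central carbon and a terminal masked aldehyde. The precursor is therefore an open chain, octadecyl 6-methoxy-5,7-dioxonon-8-enoate carrying an alkoxy group on C9 (a β-alkoxy enone as aldehyde equivalent). Alkoxide-induced attack of chain C4 on C9 with loss of alcohol closes the six-membered carbocycle, which enolizes to the resorcinol; this single operation delivers the complete target, side chain and ester included.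

Key step: step 5

Remark on the chemistry: the open chain is numbered from the ester carbon (C1) to the enol ether carbon (C9), chain C4–C9 becoming arene C1–C6; the enol ether carries octadecyl instead of a small alkyl group, so that the alcohol released on ring closure and the alkoxide base match the ester alcohol, and the diketone is drawn as its diketo tautomer although the enol should predominate.

Step 1
Reactants: 1 glutaric anhydride; 2 octadecan-1-ol
Product: 3 5-(octadecyloxy)-5-oxopentanoic acid
Conditions: 4-(dimethylamino)pyridine (5 mol%), toluene, 80 °C
Reagents that add atoms: none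
Why: nucleophilic acyl substitution (alcoholysis of a cyclic anhydride) opens the ring exactly once, because the carboxylic acid that is formed cannot acylate a second alcohol under these conditions.

Step 2
Reactants: 3 5-(octadecyloxy)-5-oxopentanoic acid
Product: 4 octadecyl 5-chloro-5-oxopentanoate
Conditions: (COCl)2, DMF (cat.), CH2Cl2, 0 °C → rt
Reagents that add atoms: oxalyl chloride, O=C(Cl)C(=O)Cl
Why: acid chloride formation through the Vilsmeier-type chloroiminium catalyst is mild, leaves the ester untouched and gives only gaseous by-products, so crude 4 should be usable directly.

Step 3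
Reactants: 5 methoxyacetyl chloride; 6 octadecyl vinyl ether
Product: 7 (E)-1-methoxy-4-(octadecyloxy)but-3-en-2-one
Conditions: 5 (1.2 equiv), pyridine (1.3 equiv), CH2Cl2, 0 °C → rt
Reagents that add atoms: none
Why: electrophilic acylation of an enol ether at its β-carbon followed by loss of HCl to pyridine (acylation of vinyl ethers with activated acid chlorides) should give the β-alkoxy enone, the α-alkoxy acid chloride being reactive enough and the conjugated E isomer being the thermodynamic one.

Step 4
Reactants: 7 (E)-1-methoxy-4-(octadecyloxy)but-3-en-2-one; 4 octadecyl 5-chloro-5-oxopentanoate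
Product: 9 octadecyl (E)-6-methoxy-9-(octadecyloxy)-5,7-dioxonon-8-enoate, via lithium enolate 8 (not isolated)
Conditions: 7 (2 equiv), LiN(SiMe3)2 (2 equiv), THF, −78 °C; then 4 (1 equiv), −78 °C; AcOH, pH 7 phosphate buffer; silica deactivated with Et3N
Reagents that add atoms: none
Why: Claisen-type C-acylation of the kinetic lithium enolate of the α-alkoxy ketone (the only enolizable position of 7) by an acid chloride at low temperature is the established entry to 1-alkoxy-1-ene-3,5-diones, half of the enolate serving as base for the acidic diketone and the cold buffered quench avoiding acid-promoted cyclodehydration.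

Step 5
Reactants: 9 octadecyl (E)-6-methoxy-9-(octadecyloxy)-5,7-dioxonon-8-enoate
Product: 11 octadecyl 3-(2,4-dihydroxy-3-methoxyphenyl)propanoate, via cyclohexenedione 10 (not isolated)
Conditions: KOC18H37 (3 equiv, from KH and octadecan-1-ol 2), 18-crown-6, degassed THF, 0 → 50 °C, Ar; then AcOH, 0 °C
Reagents that add atoms: none
Why: Excess alkoxide first parks 9 as its C6 diketonate and then, in a small equilibrium share, removes a proton from the C4 methylene next to the C5 ketone; this carbanion adds to C9, the β-carbon of the alkoxy enone, and E1cB loss of octadecan-1-olate gives cyclohexenedione 10, whose two enolizations produce the aromatic ring. The closest known reaction type is the base-induced aldol-type fold of 1,3,5-tricarbonyl chains into resorcinols (polyketide-style cyclization), here with a vinylogous ester as aldehyde equivalent so that addition–elimination replaces aldol–dehydration. The ring C4–C5–C6–C7–C8–C9 closes in the 6-endo-trig mode, and no stereocentre remains because the two sp3 centres of 10 are lost on aromatization. The step needs carbon instead of oxygen closure (oxygen attack on C9 would lead to a 4-pyranone): under stoichiometric alkoxide the O-closure is reversible, since alkoxide re-adds to the pyranone and reopens it, whereas C-closure ends in the aromatic resorcinolate and cannot revert. The crown-complexed potassium counter-ion avoids an O,O-chelated U-shaped diketonate that would hold C4 and C9 apart. Because the leaving group on C9, the base and the ester alkoxy group are all octadecyloxy, any acyl or enol ether exchange is degenerate and the octadecyl ester should survive; the cold, weakly acidic quench avoids lactonization of the 2-hydroxyaryl propanoate.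

Compound list
1 | glutaric anhydride (oxane-2,6-dione) | O=C1CCCC(=O)O1 | starting material
2 | octadecan-1-ol | CCCCCCCCCCCCCCCCCCO | starting material
3 | 5-(octadecyloxy)-5-oxopentanoic acid | CCCCCCCCCCCCCCCCCCOC(=O)CCCC(=O)O | intermediate
4 | octadecyl 5-chloro-5-oxopentanoate | CCCCCCCCCCCCCCCCCCOC(=O)CCCC(=O)Cl | intermediate
5 | methoxyacetyl chloride | COCC(=O)Cl | starting material
6 | octadecyl vinyl ether (1-(ethenyloxy)octadecane) | C=COCCCCCCCCCCCCCCCCCC | starting material
7 | (E)-1-methoxy-4-(octadecyloxy)but-3-en-2-one | COCC(=O)/C=C/OCCCCCCCCCCCCCCCCCC | intermediate
8 | lithium (1Z,3E)-1-methoxy-4-(octadecyloxy)buta-1,3-dien-2-olate (chelated enolate of 7, not isolated) | [Li+].CO/C=C(\[O-])/C=C/OCCCCCCCCCCCCCCCCCC | intermediate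
9 | octadecyl (E)-6-methoxy-9-(octadecyloxy)-5,7-dioxonon-8-enoate | CCCCCCCCCCCCCCCCCCOC(=O)CCCC(=O)C(OC)C(=O)/C=C/OCCCCCCCCCCCCCCCCCC | intermediate
10 | octadecyl 3-(5-methoxy-4,6-dioxocyclohex-2-en-1-yl)propanoate (transient, the two sp3 ring centres undefined, not isolated) | CCCCCCCCCCCCCCCCCCOC(=O)CCC1C=CC(=O)C(OC)C1=O | intermediate
11 | octadecyl 3-(2,4-dihydroxy-3-methoxyphenyl)propanoate | CCCCCCCCCCCCCCCCCCOC(=O)CCc1ccc(O)c(OC)c1O | target

Total step count: 5
Longest linear sequence: 4 steps (steps 1, 2, 4, 5 from glutaric anhydride); step 3 is the one-step side branch.

Steps most likely to fail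

1. Step 5. Ring closure may run through the diketonate oxygen instead of C4, the weakly acidic C4 methylene may fail to engage, or the diketone may be cleaved by retro-Claisen attack of alkoxide. The fallback uses known chemistry and takes the arene ready-made instead of folding it. Commercial 2-methoxybenzene-1,3-diol and acrylic acid, heated with a sulfonic acid resin (Amberlyst 15) in toluene, should undergo Friedel–Crafts hydroarylation and lactonization (the two open ring positions next to the hydroxyls are equivalent) to give 7-hydroxy-8-methoxychroman-2-one F1. Opening of this aryl lactone with KOC18H37, made from octadecan-1-ol 2 and KH in THF at 0 °C, followed by cold AcOH, should give the open hydroxy ester. This fallback sets out from 2 and comes back to the route at target 11.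

2. Step 4. The enolate may be acylated on oxygen or twice, and the sensitive alkoxyvinyl diketone may cyclodehydrate during isolation. The fallback replaces acylation by aldol addition and oxidation. Acid chloride 4 would be reduced with LiAlH(OtBu)3 (THF, −78 °C) to octadecyl 5-oxopentanoate F2. Addition of lithium enolate 8 (from 7, THF, −78 °C, AcOH quench) should give octadecyl (E)-5-hydroxy-6-methoxy-9-(octadecyloxy)-7-oxonon-8-enoate F3 as a mixture of diastereomers, whose stereocentres are of no consequence. Oxidation with Dess–Martin periodinane (NaHCO3, CH2Cl2) should then give the diketone. This fallback sets out from 4 (with 8) and comes back at 9.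

3. Step 3. The acid chloride may be dehydrochlorinated to a ketene that adds [2+2] to the vinyl ether, or the vinyl ether may oligomerize under acid, in place of C-acylation. The fallback builds the enone from an ynone. Methoxyacetyl chloride 5 with N,O-dimethylhydroxylamine hydrochloride and pyridine (CH2Cl2, 0 °C) should give N,2-dimethoxy-N-methylacetamide F4. HC≡CMgBr (THF, 0 °C, cold acidic quench) should give 1-methoxybut-3-yn-2-one F5. Conjugate addition of octadecan-1-ol 2 catalysed by 1,4-diazabicyclo[2.2.2]octane (CH2Cl2, rt) should give the E-alkoxy enone. This fallback sets out from 5 and comes back at 7.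

Further compounds
F1 | step 5 | 7-hydroxy-8-methoxychroman-2-one | COc1c(O)ccc2CCC(=O)Oc12
F2 | step 4 | octadecyl 5-oxopentanoate | CCCCCCCCCCCCCCCCCCOC(=O)CCCC=O
F3 | step 4 | octadecyl (E)-5-hydroxy-6-methoxy-9-(octadecyloxy)-7-oxonon-8-enoate (mixture of diastereomers) | CCCCCCCCCCCCCCCCCCOC(=O)CCCC(O)C(OC)C(=O)/C=C/OCCCCCCCCCCCCCCCCCC
F4 | step 3 | N,2-dimethoxy-N-methylacetamide | COCC(=O)N(C)OC
F5 | step 3 | 1-methoxybut-3-yn-2-one | COCC(=O)C#C
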